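**Assumption:** the SMILES carries no axial descriptor, so the hindered ring B–ring C axis is treated as configurationally unspecified and no atroposelective step is planned.

**Compound numbers:** 1 2-iodo-1,3,5-trimethoxybenzene, 2 1,3,5-trimethoxybenzene (one ring of the A–B unit and ring D), 3 aryllithium (not isolated), 4 arylzinc chloride (not isolated), 5 hexamethoxybiphenyl (rings A–B), 6 2-chloro-1,3-dimethoxybenzene, 7 aryl boronate (not isolated), 8 4-chloro-3,5-dimethoxyphenol (ring C), 9 biaryl phenol (rings D–C), 10 quaterphenyl monophenol, 11 target.

## The problem

Target 11 is a linear quaterphenyl of four phloroglucinol rings (ring A–ring B–ring C–ring D, a chlorinated fucol-type phlorotannin) joined by the bonds A1–B1, B5–C1 and C5–D1. Ring B keeps one hydrogen (B3), whereas ring C is fully substituted: chlorine at C3 is flanked by the hydroxyls at C2 and C4 and stands para to the hydroxyl at C6, which sits between the aryl-bearing carbons C1 and C5. Each biaryl bond has four ortho oxygens, so all three are tetra-ortho-substituted. All oxygen-free carbons of a phloroglucinol ring are equivalent, so the constitution is fixed by how often each ring is substituted and not where (once for rings A and D, twice for ring B, twice plus chlorine for ring C), and the task is control of the degree of substitution and of the ring order. There is no stereocentre, and the B5–C1 axis is unsymmetrically flanked but unspecified. The twelve free hydroxyls make 11 very easily oxidised (air, base), so they must be released last under non-oxidising conditions. The aryl chloride rules out hydrogenolytic deprotection and is a liability under the electron-rich palladium catalysts that hindered couplings need. The feature that makes the key step possible: ring C is a 4-chlorophenol (C6–OH, C3–Cl) arylated at both ortho carbons (C1 and C5), and rings A and B together form a difucol unit whose four C–H positions are equivalent by symmetry.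

## Retrosynthesis

**11 to 10.** The eleven O–methyl bonds are cut; the C6 hydroxyl of ring C is already free in 10. Methyl ethers are chosen over benzyl ethers because the chloride forbids hydrogenolysis and because the polymethoxyarenes needed are commercial. The forward step is one global Lewis-acid demethylation that leaves C–Cl and the biaryl bonds alone.

**10 to 9 + 5 (bond B5–C1).** This cut splits the molecule into two biaryl halves of almost equal size. Cutting A1–B1 or C5–D1 last would leave a terphenyl plus a single ring and gain less. Half 5 (rings A–B, hexamethoxybiphenyl) is fully symmetric. Half 9 (rings D–C) carries the only free hydroxyl and the chlorine. The forward reaction is a dehydrogenative phenol–arene cross-coupling with no halogen or boron on either partner. It must oxidise 9 and not 5, bond at the one C–H of ring C, and substitute 5 only once.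

**9 to 8 + 2 (bond C5–D1).** The same reaction type joins phenol 8 (ring C) to 1,3,5-trimethoxybenzene 2 (ring D). Phenol 8 has two equivalent ortho C–H positions and a chlorine-blocked para position, and 2 has three equivalent C–H positions, so no regiochemical question arises. The forward step must stop at mono-arylation.

**8 to 6 (C6–O bond of ring C, via 7).** The hydroxyl must stand para to chlorine and meta to both methoxy groups. Electrophilic chlorination of 3,5-dimethoxyphenol would not reliably distinguish its 2- and 4-positions. Sterically governed C–H borylation of commercial 2-chloro-1,3-dimethoxybenzene 6 reaches exactly the C–H that has no ortho neighbour, and oxidation of boronate 7 gives 8.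

**5 to 1 + 2 (bond A1–B1, via 3 and 4).** The symmetric biaryl 5 is cut into a nucleophilic and an electrophilic 2,4,6-trimethoxyphenyl unit. The nucleophile comes from commercial 1,3,5-trimethoxybenzene 2, the same compound that serves as ring D: lithiation between two methoxy groups gives aryllithium 3, and zinc chloride converts it into arylzinc chloride 4. The electrophile is commercial 2-iodo-1,3,5-trimethoxybenzene 1. A Negishi coupling is preferred to oxidative dimerisation of 2, which has no reason to stop at the dimer. It is also preferred to a boronic acid coupling, because a 2,6-dioxygenated arylboronic acid protodeboronates under aqueous base, whereas the arylzinc reagent is used under anhydrous conditions. This is the only palladium step of the route, and it is placed on the half that carries no chlorine.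

## Roads not taken

**Alternative 1:** The obvious plan cuts all three biaryl bonds as Suzuki–Miyaura couplings. Chlorination and two-fold iodination of 2 would give 1-chloro-3,5-diiodo-2,4,6-trimethoxybenzene A1. Two-fold coupling with (2,4,6-trimethoxyphenyl)boronic acid A2 would give the chloroterphenyl nonamethyl ether A3. Mono-iodination at one of its four equivalent outer C–H positions would give A4, and a third coupling with A2 would give the dodecamethyl ether A5, then demethylation.
- It needs three tetra-ortho-substituted palladium couplings, each with a 2,6-dioxygenated boronic acid that protodeboronates readily under aqueous base.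
- The ligands that make such couplings work are the ones that activate aryl chlorides, so C3–Cl is at risk three times. The chosen plan keeps its single palladium step on the chlorine-free half and uses an arylzinc reagent there.
- Three halogen atoms are installed only to be removed, and the mono-iodination of A3 is statistical.
- It is six linear steps with no convergence, against a longest linear sequence of four.

**Alternative 2:** Ring C could be built from an open chain, forming C1–C2 and C4–C5 by a double Claisen-type C-acylation of the unsymmetrical 1,3-diarylacetone A6 with a malonyl bis-electrophile (a laboratory version of the polyketide closure to phloroglucinol). This would give A7, in which ring C alone is a free triol, and its only C–H (C3) could then be chlorinated selectively. Neither hindered bond to ring C would be made by a coupling.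
- A6 needs about four steps, and the A1–B1 bond still has to be made by coupling.
- Each benzylic carbon is flanked by two ortho-methoxy groups, and O-acylation of the enol with lactone closure competes with the second C-acylation.
- The annulation is least certain exactly where the material is most valuable, and the route is about eight steps.

**Alternative 3:** Two dimerisations and a late chlorination would follow the presumed biosynthesis most literally. Oxidative dehydrodimerisation of 5 would give tetrafucol dodecamethyl ether A8 (a single constitution, for the symmetry reason above), and monochlorination would give A5.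
- A8 is as electron-rich as 5, so the coupling has no reason to stop at the tetramer.
- The chlorination must choose two inner C–H positions over four outer ones. The outer ones are more numerous, less hindered and more activated: their para-methoxy group can lie in the ring plane, whereas the para-methoxy of an inner ring is flanked by two aryl groups and twisted out of conjugation.
- The chosen plan places chlorine before any ring is joined and uses it as the para-blocking group of the phenol.

Key step: step 4

## Route

**Step 1**
Reactants: 1 2-iodo-1,3,5-trimethoxybenzene; 2 1,3,5-trimethoxybenzene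
Product: 5 2,2',4,4',6,6'-hexamethoxy-1,1'-biphenyl, via (2,4,6-trimethoxyphenyl)lithium 3 (not isolated), via (2,4,6-trimethoxyphenyl)zinc chloride 4 (not isolated)
Conditions: 2 (1.3 equiv), n-BuLi (1.25 equiv), THF, 0 °C to rt; ZnCl2 (1.3 equiv), THF, rt; then 1 (1.0 equiv), Pd2(dba)3 (1 mol %), 2-dicyclohexylphosphino-2',6'-diisopropoxybiphenyl (4 mol %), THF/NMP, 100 °C, sealed tube
Reagents that add atoms: n-butyllithium [Li]CCCC (lithium of 3); zinc chloride Cl[Zn]Cl (zinc and chlorine of 4)
Why: Directed lithiation of 2 between two methoxy groups (its three C–H positions are equivalent) gives 3, ZnCl2 converts it into 4, and Negishi cross-coupling with iodide 1 at zerovalent palladium (oxidative addition, transmetalation, reductive elimination) gives 5. The bulky dialkylbiarylphosphine is the ligand type known to allow reductive elimination of tetra-ortho-substituted biaryls, neither partner carries chlorine, and the anhydrous arylzinc reagent avoids the protodeboronation to which 2,6-dioxygenated arylboronic acids are prone.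

**Step 2**
Reactants: 6 2-chloro-1,3-dimethoxybenzene
Product: 8 4-chloro-3,5-dimethoxyphenol, via aryl pinacol boronate 7 (not isolated)
Conditions: [Ir(OMe)(cod)]2 (1.5 mol %), 4,4'-di-tert-butyl-2,2'-bipyridine, B2pin2, THF, 80 °C; then acetone, aq KHSO5 (added as 2KHSO5·KHSO4·K2SO4), rt
Reagents that add atoms: bis(pinacolato)diboron CC1(C)OB(OC1(C)C)B1OC(C)(C)C(C)(C)O1 (boron and pinacol of 7); potassium peroxymonosulfate [K+].[O-]S(=O)(=O)OO (phenol oxygen of 8)
Why: Iridium-catalysed C–H borylation is sterically governed, so only C5–H of 6 (no ortho substituent) should react and the C–Cl bond is inert; one-pot oxidation of the C–B bond of 7 (1,2-aryl shift from boron to oxygen) puts the hydroxyl para to chlorine.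

**Step 3**
Reactants: 8 4-chloro-3,5-dimethoxyphenol; 2 1,3,5-trimethoxybenzene
Product: 9 4-chloro-3,5-dimethoxy-2-(2,4,6-trimethoxyphenyl)phenol
Conditions: FeCl3 (10 mol %), t-BuOOt-Bu (1.0 equiv), 2 (4 equiv), (CF3)2CHOH, rt
Reagents that add atoms: none
Why: Iron-catalysed oxidative phenol–arene cross-coupling: 8 is bound to trivalent iron and oxidised by the peroxide to a phenoxyl radical whose only open positions are the two equivalent ortho carbons (para is blocked by chlorine), and the π-nucleophile 2 adds there before rearomatisation. Excess 2, limiting peroxide and shielding of the phenol oxygen by the new ortho aryl group should favour mono-arylation.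

**Step 4**
Reactants: 9 4-chloro-3,5-dimethoxy-2-(2,4,6-trimethoxyphenyl)phenol; 5 2,2',4,4',6,6'-hexamethoxy-1,1'-biphenyl
Product: 10 4-chloro-3,5-dimethoxy-2-(2,4,6-trimethoxyphenyl)-6-[2,4,6-trimethoxy-3-(2,4,6-trimethoxyphenyl)phenyl]phenol
Conditions: FeCl3 (20 mol %), t-BuOOt-Bu (1.5 equiv), 5 (3 equiv), (CF3)2CHOH/ClCH2CH2Cl, rt to 40 °C, slow addition of 9
Reagents that add atoms: none
Why: Oxidative (dehydrogenative) phenol–arene cross-coupling, the same known reaction type as in step 3 and the laboratory counterpart of the phenol coupling by which fucols are presumed to form, here used to join two biaryl halves. Mechanism: 9 exchanges onto FeCl3 as an iron phenolate, which the peroxide oxidises (the O–H of 9 is the weakest bond present) to an iron-bound phenoxyl radical; a C–H carbon of 5 adds to the one free ortho carbon of ring C, and loss of a second electron and two protons rearomatises both rings, with tert-butanol as the only by-product. No ring is closed and no stereocentre is set; the new B5–C1 axis forms without configurational control, which the target does not ask for. Site selectivity on 9 is structural: ring C has a single C–H and the para carbon carries chlorine, so only ortho C–C bonding can end in an aromatic product. Site selectivity on 5 is removed by symmetry: its four C–H carbons are equivalent, and each gives ring B with the required 1,3-diaryl pattern and one hydrogen left. Chemoselectivity rests on the single free hydroxyl, since only 9 can bind iron and form a phenoxyl radical, while the permethylated partner 5 can act only as a π-nucleophile comparable to 2. The conditions must supply cross- over self-coupling (ring D of a second molecule of 9 is also nucleophilic) and single arylation of 5, hence the threefold excess of 5 (recovered) and the slow addition of 9. The tetra-ortho-oxygenated bond is made by addition of a π-nucleophile to a radical, not at a crowded low-valent metal, and for the same reason the aryl chloride is not at risk.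

**Step 5**
Reactants: 10 4-chloro-3,5-dimethoxy-2-(2,4,6-trimethoxyphenyl)-6-[2,4,6-trimethoxy-3-(2,4,6-trimethoxyphenyl)phenyl]phenol
Product: 11 4-chloro-2-(2,4,6-trihydroxyphenyl)-6-[2,4,6-trihydroxy-3-(2,4,6-trihydroxyphenyl)phenyl]benzene-1,3,5-triol
Conditions: BBr3 (24 equiv), CH2Cl2, −78 °C to rt; then MeOH, degassed H2O, under Ar
Reagents that add atoms: none
Why: Lewis-acid cleavage of aryl methyl ethers: BBr3 coordinates each methoxy oxygen and bromide removes the methyl group by SN2, and the aryl borates are hydrolysed on work-up. The aryl chloride and biaryl bonds are inert, and excess reagent with long reaction time addresses the doubly flanked methoxy groups.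

## Compound list

1 | 2-iodo-1,3,5-trimethoxybenzene | COc1cc(OC)c(I)c(OC)c1 | starting material
2 | 1,3,5-trimethoxybenzene | COc1cc(OC)cc(OC)c1 | starting material
3 | (2,4,6-trimethoxyphenyl)lithium | COc1cc(OC)c([Li])c(OC)c1 | intermediate (not isolated)
4 | (2,4,6-trimethoxyphenyl)zinc chloride | COc1cc(OC)c([Zn]Cl)c(OC)c1 | intermediate (not isolated)
5 | 2,2',4,4',6,6'-hexamethoxy-1,1'-biphenyl | COc1cc(OC)c(-c2c(OC)cc(OC)cc2OC)c(OC)c1 | intermediate
6 | 2-chloro-1,3-dimethoxybenzene | COc1cccc(OC)c1Cl | starting material
7 | 2-(4-chloro-3,5-dimethoxyphenyl)-4,4,5,5-tetramethyl-1,3,2-dioxaborolane | COc1cc(B2OC(C)(C)C(C)(C)O2)cc(OC)c1Cl | intermediate (not isolated)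
8 | 4-chloro-3,5-dimethoxyphenol | COc1cc(O)cc(OC)c1Cl | intermediate
9 | 4-chloro-3,5-dimethoxy-2-(2,4,6-trimethoxyphenyl)phenol | COc1cc(OC)c(-c2c(O)cc(OC)c(Cl)c2OC)c(OC)c1 | intermediate
10 | 4-chloro-3,5-dimethoxy-2-(2,4,6-trimethoxyphenyl)-6-[2,4,6-trimethoxy-3-(2,4,6-trimethoxyphenyl)phenyl]phenol | COc1cc(OC)c(-c2c(OC)c(Cl)c(OC)c(-c3c(OC)cc(OC)c(-c4c(OC)cc(OC)cc4OC)c3OC)c2O)c(OC)c1 | intermediate
11 | 4-chloro-2-(2,4,6-trihydroxyphenyl)-6-[2,4,6-trihydroxy-3-(2,4,6-trihydroxyphenyl)phenyl]benzene-1,3,5-triol | Oc1cc(O)c(-c2c(O)cc(O)c(-c3c(O)c(Cl)c(O)c(-c4c(O)cc(O)cc4O)c3O)c2O)c(O)c1 | target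

## Step count and least certain steps

Total step count: 5. Longest linear sequence: 4 steps (steps 2, 3, 4, 5, from 6); step 1 is a one-step branch that supplies 5.

**Step 4 (key step).**
- The phenoxyl radical of 9 has no ortho or para donor (both methoxy groups are meta to oxygen) and its hydroxyl is flanked by an aryl group, so oxidation of 9 may be slow compared with oxidation and homocoupling of the electron-rich partner 5.
- Ring D of 9 or a second C–H of 5 may enter the coupling, giving oligomers.
- The product phenol may be oxidised further at the chlorine-bearing para carbon with loss of chloride.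
- Fallback (polar ligand coupling at tetravalent lead in place of radical dehydrogenative coupling): setting out from 5, direct plumbation with Pb(OAc)4 in CHCl3 should give (2,2',4,4',6,6'-hexamethoxybiphenyl-3-yl)lead triacetate F1, at any of the four equivalent C–H positions. Pinhey ortho-arylation of phenol 9 with F1 (pyridine, CHCl3, 40–60 °C) transfers the aryl group to the single ortho C–H of ring C through an aryloxy–lead intermediate, a process that tolerates di-ortho-substituted aryl groups. The route is rejoined at 10.

**Step 3.**
- A second arylation at the other ortho carbon of 8 would give the symmetric 2,6-diarylphenol, and 2 may homocouple. The same doubt about the ease of phenoxyl formation applies as in step 4.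
- Fallback (halogen/boron cross-coupling): setting out from 8, monobromination with N-bromosuccinimide (CH2Cl2, −20 °C) at one of the two equivalent ortho positions should give 2-bromo-4-chloro-3,5-dimethoxyphenol F2. Suzuki–Miyaura coupling of F2 with commercial (2,4,6-trimethoxyphenyl)boronic acid A2 (Pd(OAc)2, SPhos, K3PO4, toluene/H2O, 90 °C) should be selective for C–Br over the doubly flanked C–Cl. The route is rejoined at 9.

**Step 5.**
- Ether cleavage may be incomplete at the methoxy groups flanked by two substituents, leaving partially methylated phenols that are hard to separate from 11, and the dodecaphenol may oxidise during isolation.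
- Fallback (isolation through a stable derivative): setting out from 10, the crude product of the BBr3 reaction is peracetylated (Ac2O, pyridine) to the dodecaacetate 4-chloro-2-(2,4,6-triacetoxyphenyl)-6-[2,4,6-triacetoxy-3-(2,4,6-triacetoxyphenyl)phenyl]benzene-1,3,5-triyl triacetate F3. F3 is purified on silica away from under-demethylated material and then deacetylated by acid-catalysed methanolysis (HCl in degassed MeOH, rt, Ar). The route is rejoined at 11.

**Step 1.**
- Transmetalation and reductive elimination at the crowded palladium centre may be slow, so that hydrodeiodination of 1 and aryl scrambling with homocoupling compete; incomplete lithiation of 2 would lower the amount of 4 available.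
- Fallback (reductive homocoupling on copper in place of palladium cross-coupling): setting out from 1, classical Ullmann coupling of two molecules of the iodide with activated Cu bronze (4 equiv, neat, 230 °C, sealed tube) should give 5 directly through aryl–copper intermediates. No organometallic partner has to be prepared and no ligand-dependent reductive elimination is involved. This fallback makes no new compound (F0) and rejoins the route at 5.

## Further compounds

F1 | step 4 | (2,2',4,4',6,6'-hexamethoxybiphenyl-3-yl)lead triacetate | COc1cc(OC)c(-c2c(OC)cc(OC)c([Pb](OC(C)=O)(OC(C)=O)OC(C)=O)c2OC)c(OC)c1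
F2 | step 3 | 2-bromo-4-chloro-3,5-dimethoxyphenol | COc1cc(O)c(Br)c(OC)c1Cl
F3 | step 5 | 4-chloro-2-(2,4,6-triacetoxyphenyl)-6-[2,4,6-triacetoxy-3-(2,4,6-triacetoxyphenyl)phenyl]benzene-1,3,5-triyl triacetate | CC(=O)Oc1cc(OC(C)=O)c(-c2c(OC(C)=O)cc(OC(C)=O)c(-c3c(OC(C)=O)c(Cl)c(OC(C)=O)c(-c4c(OC(C)=O)cc(OC(C)=O)cc4OC(C)=O)c3OC(C)=O)c2OC(C)=O)c(OC(C)=O)c1
F0 | step 1 | none | none
A1 | alternative 1 | 1-chloro-3,5-diiodo-2,4,6-trimethoxybenzene | COc1c(Cl)c(OC)c(I)c(OC)c1I
A2 | alternative 1 | (2,4,6-trimethoxyphenyl)boronic acid | COc1cc(OC)c(B(O)O)c(OC)c1
A3 | alternative 1 | 5'-chloro-2,2',2'',4,4',4'',6,6',6''-nonamethoxy-1,1':3',1''-terphenyl | COc1cc(OC)c(-c2c(OC)c(Cl)c(OC)c(-c3c(OC)cc(OC)cc3OC)c2OC)c(OC)c1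
A4 | alternative 1 | 5'-chloro-3-iodo-2,2',2'',4,4',4'',6,6',6''-nonamethoxy-1,1':3',1''-terphenyl | COc1cc(OC)c(-c2c(OC)c(Cl)c(OC)c(-c3c(OC)cc(OC)c(I)c3OC)c2OC)c(OC)c1
A5 | alternative 1 | 2-chloro-1,3,5-trimethoxy-4-(2,4,6-trimethoxyphenyl)-6-[2,4,6-trimethoxy-3-(2,4,6-trimethoxyphenyl)phenyl]benzene (dodecamethyl ether of 11) | COc1cc(OC)c(-c2c(OC)cc(OC)c(-c3c(OC)c(Cl)c(OC)c(-c4c(OC)cc(OC)cc4OC)c3OC)c2OC)c(OC)c1
A6 | alternative 2 | 1-(2,2',4,4',6,6'-hexamethoxybiphenyl-3-yl)-3-(2,4,6-trimethoxyphenyl)propan-2-one | COc1cc(OC)c(CC(=O)Cc2c(OC)cc(OC)c(-c3c(OC)cc(OC)cc3OC)c2OC)c(OC)c1
A7 | alternative 2 | 2-(2,4,6-trimethoxyphenyl)-4-[2,4,6-trimethoxy-3-(2,4,6-trimethoxyphenyl)phenyl]benzene-1,3,5-triol | COc1cc(OC)c(-c2c(O)cc(O)c(-c3c(OC)cc(OC)c(-c4c(OC)cc(OC)cc4OC)c3OC)c2O)c(OC)c1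
A8 | alternative 3 | 1,3,5-trimethoxy-2-(2,4,6-trimethoxyphenyl)-4-[2,4,6-trimethoxy-3-(2,4,6-trimethoxyphenyl)phenyl]benzene (tetrafucol dodecamethyl ether) | COc1cc(OC)c(-c2c(OC)cc(OC)c(-c3c(OC)cc(OC)c(-c4c(OC)cc(OC)cc4OC)c3OC)c2OC)c(OC)c1
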